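You read each of these flasks at 6.0 h, so the first thing to ask is what must happen before that hour for free enzyme to stay in the flask.

    free enzyme → unfolded enzyme (k1 = 4.0 × 10⁻⁵ /min, Ea1 = 229 kJ/mol)
    starting material + free enzyme → target + free enzyme, rate k2*[starting material]*[free enzyme]/(1 + ([starting material]/Km2)) (Km2 = 32 mM, k2 = 6600 /M/min, Ea2 = 52.0 kJ/mol)
    precatalyst → free enzyme (k3 = 0.012 /min, Ea3 = 100 kJ/mol)
    starting material + protic impurity → quenched substrate (k4 = 0.064 /M/min, Ea4 = 66.0 kJ/mol)
    free enzyme + stray impurity → spent catalyst (k5 = 4.9 × 10⁵ /M/min, Ea5 = 14.0 kJ/mol)
    (constants at 40 °C)

| setting | Tuesday's | Monday's | Friday's |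
|---|---|---|---|
| starting material | 0.050 M | 0.050 M | 0.050 M |
| protic impurity | 0.0250 M | 0.0250 M | 0.0250 M |
| precatalyst | 10 µM | 10 µM | 10 µM |
| stray impurity | 5.3 µM | 5.3 µM | 5.3 µM |
| temperature | 10 °C | −20 °C | 40 °C |
| time | 6.0 h | 6.0 h | 6.0 h |

- the flask with the highest amount of target, in percent of the starting material charged ("all alike" if they lie within 1.5 percentage points) (Tuesday's / Monday's / Friday's / all alike)
- final target, as a percentage of the starting material charged, in Tuesday's
- final target, as a percentage of the starting material charged, in Monday's
- final target, as a percentage of the starting material charged, in Friday's

- at 40 °C the constants are as listed, elsewhere as the activation energies make them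

Here is my own reckoning. Free enzyme makes the target, but the stray impurity destroys it. At 40 °C, with the stray impurity at its charge, each free enzyme is lost at 2.60 /min, and the precatalyst opens at 0.012 /min, so loss is much faster than release. While stray impurity lasts, then, newly released enzyme barely survives. The precatalyst opens by first-order decay, so in Friday's the time is ln(charge of precatalyst / (that charge minus the charge of stray impurity)) divided by the release constant, which gives 1.05 h. Call this t_b, the breakthrough time: the time the precatalyst needs to release as much enzyme as the flask holds stray impurity. It marks the end of an induction period.

Cooling slows release more steeply than it slows the loss, so I keep the same picture in the cold flasks and work in powers of ten. The release constant loses Ea/(2.3 R) × (1/T − 1/T_ref) powers of ten, where Ea is its activation energy, R the gas constant, T the flask's temperature and T_ref the 40 °C of the listed constants. That is 1.77 powers for Tuesday's at 10 °C and 3.96 for Monday's at −20 °C. The breakthrough time grows by the same powers, to 61.6 h for Tuesday's and 397 d for Monday's. Friday's breaks through before the reading, while Tuesday's and Monday's do not. Ranking the flasks by reading time over t_b gives Friday's.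

The same t_b gives Friday's yield. Until Friday's breakthrough I let the quench by protic impurity run unopposed at 0.00160 /min, taking that impurity at its charge, and this leaves 90.4% of the starting material. After that, the 4.70 µM of surviving enzyme, credited in full and at the charged starting material, consumes it at 0.0121 /min, faster than the quench. Target therefore takes a share of 88.3%, and Friday's comes to 79.9%. For the two cold flasks I commit to no figure beyond their place before t_b.

The forecast names Friday's, with 81% there (from 76% to 85%), 0.016% in Tuesday's and <0.001% in Monday's. Its ground is that the stray impurity “kills enzyme almost as fast as it is released”. Its Friday's figure is higher than mine.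

The simulated flasks give 80.7% in Friday's, 0.0160% in Tuesday's and 0% in Monday's, so Friday's leads, as forecast. Friday's target has come to rest: 0.284% starting material stands at 6.00 h, and target reads 81.0% at 60.0 h. Monday's, with t_b at 397 d, still holds 99.1% of its stray impurity at 60.0 h, with target 0%. Tuesday's is still moving: its t_b of 61.6 h lies close to 60.0 h, where its stray impurity is down to 2.02% of charge and its target has reached 0.399%.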